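Readings and results come from a simulation with made-up constants, and the scatter is random.

all flasks: starting material 0.050 M; free catalyst 2 mol%
- delta: second substrate 0.75 equiv; partner 1.2 equiv; temperature 70 °C; run made earlier
- teal: second substrate 0.500 equiv; partner 1.20 equiv; temperature 70 °C; time 50 min
- ochre: second substrate 0.500 equiv; partner 1.20 equiv; temperature 45 °C; time 50 min
- amber: second substrate 0.500 equiv; partner 1.20 equiv; temperature 95 °C; time 50 min

- delta (time / min: target / %, isomer of the product / %, starting material / %): 0.250: 1.1, 0.2, 98.6; 0.833: 2.6, 0.5, 96.1; 1.33: 4.5, 0, 94.1; 2.00: 7.6, 0.1, 92.2; 3.00: 11.3, 0.2, 87.7; 4.00: 14.3, 0.3, 85.0; 5.00: 17.0, 1.0, 82.1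

(readings scatter by 0.5 percentage points)

1. the flask with the highest share of target in all that became target or isomer of the product ("all alike" if they lie within 1.5 percentage points) (teal / ochre / amber / all alike)
2. share of target in all that became target or isomer of the product, teal
3. share of target in all that became target or isomer of the product, ochre
4. share of target in all that became target or isomer of the product, amber

- the earlier runs do not show what temperature does; that part of a forecast is a guess

**Early readings.** At early times the delta run builds target steadily, to 17.0% of the charge after 5.00 min, while isomer of the product reaches 1.00%, against a scatter of 0.5 percentage points. The readings cannot tell whether isomer comes from target or forms beside it; we assume it comes from target, so that time in the flask is what costs us.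

**Loss constant.** For target made at a steady pace, and before the loss shortens the target present, the isomer formed equals the constant times final target times time, over 2. Applied to the last 3 delta readings together, this gives 0.0170 min⁻¹, our loss constant: the fraction of the target present that turns into isomer of the product each minute, a pseudo-first-order constant. Each isomer reading behind it carries the scatter, so it is rough.

**Going round.** We now reckon teal at 70 °C, letting target be made steadily for 50 min. On the first round we count everything made as target throughout, so the isomer share is 0.426 and the share of target is 57.4%. But the target present is that share of what was made, so less isomer forms, and putting this back gives 75.5%.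

**The decision.** Teal's loss grows with constant times time, so we would keep the charges and 50 min and run the cooler ochre at 45 °C next, with 75.5% as the figure to beat. How far the constant falls there is a guess.

**The forecast.** The forecast names ochre highest, with 91% for teal, 95% for ochre and 83% for amber: “Temperature is a guess: heat usually favours the isomer”. Its teal figure stands above our 75.5%.

**The flasks.** Ochre is highest at 90.2%, while teal gives 80.3% and amber 71.8%.

    starting material + free catalyst ⇌ catalyst intermediate A (K = 2600 L mol⁻¹, k = 97.2 L mol⁻¹ min⁻¹, Ea = 69.0 kJ mol⁻¹, ΔH = −44.0 kJ mol⁻¹)
    partner + catalyst intermediate A → free catalyst + target (k = 91.0 L mol⁻¹ min⁻¹, Ea = 54.0 kJ mol⁻¹)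
    second substrate + free catalyst ⇌ catalyst intermediate B (K = 91.0 L mol⁻¹, k = 168 L mol⁻¹ min⁻¹, Ea = 35.0 kJ mol⁻¹, ΔH = −60.0 kJ mol⁻¹)
    partner + catalyst intermediate B → free catalyst + second product (k = 273 L mol⁻¹ min⁻¹, Ea = 60.0 kJ mol⁻¹)
    partner → decomposed reagent (k = 0.0287 min⁻¹, Ea = 115 kJ mol⁻¹)
    target + free catalyst ⇌ isomer of the product + free catalyst, rate k6*[free catalyst]*[target] forward; the back reaction follows from the equilibrium constant (K = 31.3, k = 41.4 L mol⁻¹ min⁻¹, Ea = 57.0 kJ mol⁻¹, ΔH = −12.0 kJ mol⁻¹)
    (constants at 70 °C)

**Constant again.** At the asked time teal holds partner at 0.307% of its own charge, and over the next 450 min its target falls from 44.3% to 32.3% of the charge, a loss constant of 7.06 × 10⁻⁴ min⁻¹, far below the 0.0170 min⁻¹ read in the delta run, with free catalyst down to 1.75% of the catalyst charged and catalyst intermediate A, the resting state, at 96.8%. Amber, with partner at 0% of its own charge, drops target from 25.6% to 3.40% over the same stretch, a loss constant of 0.00449 min⁻¹, with free catalyst at 3.34%.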